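Slowness is brief in these runs: Saturday's run reads 95.0% D at 1.00 min and 99.2% at 3.00 min, and Wednesday's run reads 10.9% at 3.00 min and 10.9% at 20.0 min. So read the charges rather than the clock.

all flasks: G 0.050 M
- Wednesday's: E 0.020 M; run made earlier
- Saturday's: E 0.16 M; run made earlier
- delta: E 0.0250 M; time 40 min
- beta: E 0.200 M; time 40 min

- Wednesday's (time / min: D / %): 3.00: 10.9; 6.00: 10.6; 8.00: 11.0; 12.0: 11.1; 15.0: 11.0; 20.0: 10.9
- Saturday's (time / min: D / %): 1.00: 95.0; 3.00: 99.2; 6.00: 99.8; 8.00: 100.0; 12.0: 99.3; 15.0: 99.9; 20.0: 100.1

(standard deviation of a reading: 0.3 percentage points)

* which of these holds the largest part of the G at the end of delta (D / G / J)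
* which of these holds the largest part of the G at the end of beta (D / G / J)
* D at the end of beta, in percent of the G charged

- the numbers in the tables scatter by 0.3 percentage points (one standard deviation)

Each G needs two E to become D. For beta, the E charged over twice the G charged is 2.00; call this ratio the cover. Below one, the cover is also the ceiling on D as a fraction of the G charged.

Now go down the recipes. Wednesday's run has a cover of 0.200, and its D stays flat near 11.0%, under that ceiling. Saturday's run has a cover of 1.60, and its D reads 100.1% at 20.0 min. Delta has a cover of 0.250, a little above Wednesday's, so you expect a similar stop with G in the lead. Beta's cover is above Saturday's, so you expect D to fill beta. The open point is the stretch from 20.0 min to 40 min, though Saturday's readings from 3.00 min on show no drift beyond their scatter.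

The forecast names G for delta, D for beta and 100% D in beta, and says that this “assumes D stays stable beyond 20 min”.

Delta ends with G at 66.1%, J at 18.7% and D at 15.2%. Beta ends with D at 100%. The forecast held.

    G + E → J + Z (k = 0.840 M⁻¹ s⁻¹)
    E + J → D + Z (k = 2.50 M⁻¹ s⁻¹)
    2 E → L (k = 0.0330 M⁻¹ s⁻¹)

Beta, with its cover of 2.00, ends with G at 0% and E at 2.9% of its own charge, and G is the charge that runs out first there, the limiting reagent. Raise the G in beta to 0.12 M and the cover falls to 0.833, below one. That puts the ceiling on D at 83.3% of the G charged. This neighbouring flask gives D at 74.4%, under the ceiling, with E at 0% of its charge, J at 8.42% and G at 17%.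

Readings and results stem from a simulated flask with made-up constants, noise included.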